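## Structural features

The target is (R)-8-hydroxy-3-(11-hydroxyundecyl)-6-methoxy-3,4-dihydroisocoumarin, a benzene ring A fused along C4a–C8a to a six-membered δ-lactone ring B (C1 carbonyl, O2, C3, C4). Ring A carries a free phenol at C8, peri to the C1 carbonyl and hydrogen-bonded to it, and a methyl ether at C6, while C5 and C7 are unsubstituted and strongly activated towards electrophiles. C3 is the only stereocentre; it is bonded to O2, to the C4 methylene and to an unbranched eleven-carbon chain ending in a primary alcohol, so there is no neighbouring stereocentre to relay from, and its two carbon substituents differ little in size. The fragile elements are the lactone (opened by hydroxide or alkoxide), the C3–O2 bond that carries the configuration, the electron-rich arene, and the need to tell O8 from O6. The skeleton is simple; the real difficulty is to set an isolated stereocentre in high enantiopurity and to bring in the long functionalised chain and the O6/O8 differentiation in a short sequence. The key step uses the fact that C3 is attached only to O2, C4 and the chain: removing H from C3 and C4 gives a planar 3-alkylisocoumarin, whose ring B can be assembled from the carboxyl group (C1, O2) and the single free ortho C–H (future C4a) of a 2,4-dioxygenated benzoic acid, plus a two-carbon acylmethyl unit (C4, C3) that already carries the chain.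

## Logic of the disconnections

11 to 10: the O8–CH3 bond and the O–CH2Ph bond at the chain terminus are put back. Both ethers can fall in one Lewis-acid operation because O8 sits peri to the C1 carbonyl and is activated by chelation, while O6–CH3 has no such neighbour. The gain is that phenol and alcohol stay masked through the basic and metal-catalysed steps. The forward step must discriminate O8 from O6, must not ionise C3–O2, and must keep the liberated benzyl cation away from ring A.

10 to 9: the C3–H and C4–H bonds are removed. This erases the only stereocentre and gives a flat, achiral enol lactone, so no chiral building block is needed. The forward step needs a hydrogenation catalyst that selects one face of C3=C4 when C3 carries an unbranched alkyl group, and that leaves the benzyl ether, both arenes and the lactone carbonyl alone.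

9 to 6 and 7 (through 8): the C4a–C4 and O2–C3 bonds are cut. The carbon that becomes C4a carries the only ortho C–H of 7, and the acyl carbon of 6 is already at the oxidation level of C3. Two fragments of similar size are joined, ring B is closed and the whole chain is attached in one operation, without a halogenated arene. The forward step demands site-selective C–H metalation, carbene transfer from an enolisable alkyl keto ylide, and ring closure through oxygen with loss of water.

6 to 2 and 3 (through 4 and 5): the bond between the ylide carbon and the acyl carbon is cut, because the acyl carbon is the carboxyl carbon of 2. The gain is a bench-stable, non-diazo carbene precursor made from 2 and 3 alone. The forward step needs an acyl activation that tolerates the strongly basic ylide, and enough ylide to deprotonate the first-formed acylsulfoxonium salt.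

2 to 1: the O–CH2Ph bond is cut. The terminal hydroxyl must be masked, or it would compete in acyl activation and consume the ylide. Benzyl is chosen because it survives base, rhodium catalysis and homogeneous hydrogenation, and leaves in the same operation as the O8 methyl group. Going through the free acid 2, not an ester, avoids base-mediated etherification next to an ester and saves a step. The forward step needs O-alkylation of the alkoxide in preference to the carboxylate.

## Other disconnections considered

Alternative 1: Ring A is made last; the cuts are C8–C8a and C4a–C5. They lead back to the electron-rich diene 1,3-dimethoxy-1-(trimethylsilyloxy)buta-1,3-diene A1 and the enantiopure ynoate methyl (R)-16-(tert-butyldimethylsilyloxy)-5-(triethylsilyloxy)hexadec-2-ynoate A2. In the forward sense a thermal Diels–Alder reaction would join the CH2 terminus of A1 to the β-carbon of A2 and the ketene-acetal terminus of A1 to the α-carbon of A2. Loss of the acetal methoxy group would aromatise the adduct to the salicylate methyl (R)-2-[13-(tert-butyldimethylsilyloxy)-2-(triethylsilyloxy)tridecyl]-6-hydroxy-4-methoxybenzoate A3. Removal of both silyl groups from A3 and lactonisation of the freed C3 hydroxyl onto the ester would then finish 11.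
- In favour: the regiochemistry is polarity-matched. In A3 the O8–H and O6–CH3 groups emerge already differentiated, so no selective demethylation is needed. C3 comes from a resolved building block, so its enantiopurity does not depend on a late catalytic step. On these last two points the alternative is the better plan.
- Against: β-alkyl ynoates are sluggish partners for such dienes, so forcing conditions would be needed that the hydrolytically labile A1 tolerates poorly. A2 needs several steps of its own (resolved epoxide, alkynylation with a propiolate anion, two different silyl ethers). Ring A, which the chosen plan buys as 7, is built from scratch.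
- Comparison: structurally the chosen plan forms ring B and leaves ring A untouched, and this one does the reverse. Mechanistically a concerted cycloaddition–aromatisation to A3 has no site-selectivity question; the chosen plan is equal there because 7 has a single ortho C–H. In step economy the alternative should need about eight or nine steps against five.

Alternative 2: The cut is O2–C3, made by oxygen insertion. The precursor is racemic 2-(11-hydroxyundecyl)-5,7-dimethoxyindan-1-one A4. In the forward sense a Baeyer–Villiger monooxygenase would oxidise one enantiomer of A4 while C2 epimerises, with migration of C2 with retention, to give (R)-3-(11-hydroxyundecyl)-6,8-dimethoxy-3,4-dihydroisocoumarin A5. Chelation-controlled demethylation of A5 at O8 would complete 11.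
- In favour: A5 is one step from the target and the chain alcohol needs no protecting group. The ring oxygen and the configuration arrive in one step with air as oxidant and no precious metal. A dynamic resolution can in principle convert all of the racemate. On protecting-group economy and on the length of the end-game the alternative is the better plan.
- Against: on migratory aptitude an electron-rich aryl group should move in preference to a secondary alkyl, so the enzyme would have to overrule the intrinsic regiochemistry. It would also have to accept a long amphiphilic C11 chain and a peri-methoxy group, which goes well beyond the short 2-alkyl groups typical of such substrates. The basic medium needed for epimerisation threatens the lactone. A4 is poorly soluble in water and itself needs about three steps.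
- Comparison: both plans create C3 late from an achiral or racemic precursor. One relies on a retentive migration inside an enzyme pocket, the other on face-selective hydrogen delivery by a small-molecule catalyst with close substrate analogy. The step counts are similar, but the uncertainty of the enzymatic step is much higher.

Alternative 3: The cuts are C8a–C4a (aldol) and C1–O2 (lactone). The precursor is the diketo-dioxinone (R)-6-[17-(benzyloxy)-2,4-dioxo-6-(triethylsilyloxy)heptadecyl]-2,2-dimethyl-4H-1,3-dioxin-4-one A6. In the forward sense an amine base would trigger aldol closure and dehydration of A6 to the resorcylate acetonide (R)-5-[13-(benzyloxy)-2-(triethylsilyloxy)tridecyl]-7-hydroxy-2,2-dimethyl-4H-benzo[d][1,3]dioxin-4-one A7. A fluoride source would then free the C3 alkoxide of A7, which opens the benzodioxinone to give (R)-3-[11-(benzyloxy)undecyl]-6,8-dihydroxy-3,4-dihydroisocoumarin A8. Selective methylation of A8 at O6 (O8–H is tied up in the hydrogen bond to C1=O) and hydrogenolysis of the benzyl ether would give 11.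
- In favour: the conditions are very mild, and the oxygenation pattern of ring A in A7 and A8 is unambiguous. No demethylation is needed. C3 is fixed before the rings are made, so its enantiopurity is not at stake in the key step. On mildness and on certainty of configuration the alternative is the equal or the better plan.
- Against: A6 is a sensitive tricarbonyl that needs a long assembly (dioxinone acylation, chain extension with a chiral β-silyloxy acyl unit). An extra regioselective methylation of A8 is required. Ring A is again built from acyclic material.
- Comparison: this plan makes both rings in one pot by polyketide-type condensation, while the chosen plan makes only ring B by C–H functionalisation. The alternative should exceed ten steps against five, so it is clearly worse on step economy.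

Key step: step 3

Assumption: the configuration is read from the SMILES as 3R. In step 4 the ligand hand written, (S,S)-SINpEt [1,3-bis((S)-1-(naphthalen-1-yl)ethyl)imidazolin-2-ylidene] with (S,S)-1,2-diphenylethylenediamine, is taken as the one that delivers 3R, and the mirror-image pair is to be used if a test reduction shows the opposite sense.

## Route

Step 1
Reactants: 1 12-hydroxydodecanoic acid
Product: 2 12-(benzyloxy)dodecanoic acid
Conditions: NaH (2.5 equiv), BnBr (1.2 equiv), Bu4NI (cat.), THF–DMF, 0 °C to rt; aq. NaOH, 50 °C; then HCl
Reagents that add atoms: benzyl bromide, BrCc1ccccc1
Why: Williamson ether synthesis on the dianion; the alkoxide is far more nucleophilic than the carboxylate, so the ether should form in preference, the brief hydroxide hold saponifies any benzyl ester formed at the carboxylate, and acidification returns the free acid.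

Step 2
Reactants: 2 12-(benzyloxy)dodecanoic acid; 3 trimethylsulfoxonium iodide
Product: 6 13-(benzyloxy)-1-[dimethyl(oxo)-λ6-sulfanylidene]tridecan-2-one, via dimethylsulfoxonium methylide 4 (not isolated), via acyl imidazolide 5 (not isolated)
Conditions: 3 (3 equiv), KOtBu (3 equiv), THF, reflux; separately 2, CDI (1.1 equiv), THF, rt; combine at 0 °C to rt
Reagents that add atoms: none
Why: Acylation of a sulfoxonium methylide by an activated carboxylic acid (Corey–Chaykovsky-type ylide acylation); the imidazolide should transfer the acyl group to the ylide carbon, and the excess ylide deprotonates the acylsulfoxonium salt to the stabilised keto ylide, which does not react further. The benzyl ether is inert to the base.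

Step 3
Reactants: 6 13-(benzyloxy)-1-[dimethyl(oxo)-λ6-sulfanylidene]tridecan-2-one; 7 2,4-dimethoxybenzoic acid
Product: 9 3-[11-(benzyloxy)undecyl]-6,8-dimethoxyisocoumarin, via keto acid 8 (not isolated)
Conditions: 7 (1.5 equiv), [Cp*RhCl2]2 (4 mol%), AgSbF6 (16 mol%), NaOAc (30 mol%), CF3CH2OH, 80 °C, N2
Reagents that add atoms: none
Why: This is the carboxylate-directed C–H acylmethylation of a benzoic acid with a sulfoxonium ylide followed by annulation, a known reaction type under trivalent rhodium (or divalent ruthenium) catalysis. The cationic Cp*Rh carboxylate of 7 should cleave the C6–H bond by concerted metalation–deprotonation to give a five-membered rhodacycle. The ylide carbon of 6 then binds to rhodium and loses dimethyl sulfoxide to give a rhodium carbene, which inserts into the aryl–rhodium bond (forming C4a–C4); protonation of the rhodium–carbon bond releases keto acid 8 and returns the catalyst. Ring B closes by 6-exo-trig addition of the carboxyl oxygen to the ketone carbonyl and loss of water from the lactol (forming O2–C3), helped by the fluorinated alcohol and the Lewis-acidic metal salts. No stereocentre is formed. The step needs site selectivity, which is secured because C6 is the only ortho C–H of 7 (the other ortho position carries OMe, which also excludes double acylmethylation). It also needs closure through oxygen in preference to carbon, which the carboxylate nucleophile and the acidic medium secure. The benzyl ether has no directing group and the aryl methyl ethers are inert, so the chain and both ring oxygens should pass through unchanged.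

Step 4
Reactants: 9 3-[11-(benzyloxy)undecyl]-6,8-dimethoxyisocoumarin
Product: 10 (R)-3-[11-(benzyloxy)undecyl]-6,8-dimethoxy-3,4-dihydroisocoumarin
Conditions: [Ru(cod)(2-methylallyl)2] (2 mol%), (S,S)-SINpEt·HBF4, KOtBu, (S,S)-1,2-diphenylethylenediamine (precatalyst formed in hexane, 70 °C); NaOtBu (10 mol%), H2 (50 bar), toluene, 25 °C
Reagents that add atoms: none
Why: Enantioselective hydrogenation of a 3-substituted isocoumarin with a chiral ruthenium N-heterocyclic carbene diamine catalyst; the ruthenium hydride should add across the polarised C3=C4 bond of the planar enol lactone from the face chosen by the ligand pocket, so C3 is set by catalyst control alone (3R with the ligand hand of the assumption). The homogeneous catalyst under these mild conditions is not expected to hydrogenolyse the benzyl ether or reduce either benzene ring or the lactone carbonyl.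

Step 5
Reactants: 10 (R)-3-[11-(benzyloxy)undecyl]-6,8-dimethoxy-3,4-dihydroisocoumarin
Product: 11 (R)-8-hydroxy-3-(11-hydroxyundecyl)-6-methoxy-3,4-dihydroisocoumarin (CNP0140068.1)
Conditions: BCl3 (5 equiv), C6HMe5 (3 equiv), CH2Cl2, −78 to 0 °C; then H2O
Reagents that add atoms: none
Why: Lewis-acid ether cleavage; BCl3 chelated between the C1 carbonyl and O8 should cleave only that methyl ether (the C6 ether has no chelating neighbour) and also the primary benzyl ether, with pentamethylbenzene trapping the benzyl cation by Friedel–Crafts alkylation so that ring A is not benzylated. The C3–O2 bond is not ionised at or below 0 °C, so the configuration is kept; water hydrolyses the boron–oxygen bonds.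

## Compound list

1 | 12-hydroxydodecanoic acid | OCCCCCCCCCCCC(=O)O | starting material
2 | 12-(benzyloxy)dodecanoic acid | O=C(O)CCCCCCCCCCCOCc1ccccc1 | intermediate
3 | trimethylsulfoxonium iodide | C[S+](C)(C)=O.[I-] | starting material
4 | dimethylsulfoxonium methylide | CS(C)(=O)=C | intermediate
5 | 1-[12-(benzyloxy)dodecanoyl]-1H-imidazole (acyl imidazolide) | O=C(CCCCCCCCCCCOCc1ccccc1)n2ccnc2 | intermediate
6 | 13-(benzyloxy)-1-[dimethyl(oxo)-λ6-sulfanylidene]tridecan-2-one | CS(C)(=O)=CC(=O)CCCCCCCCCCCOCc1ccccc1 | intermediate
7 | 2,4-dimethoxybenzoic acid | COc1ccc(C(=O)O)c(OC)c1 | starting material
8 | 2-[13-(benzyloxy)-2-oxotridecyl]-4,6-dimethoxybenzoic acid (keto acid) | COc1cc(OC)c(C(=O)O)c(CC(=O)CCCCCCCCCCCOCc2ccccc2)c1 | intermediate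
9 | 3-[11-(benzyloxy)undecyl]-6,8-dimethoxyisocoumarin | COc1cc(OC)c2c(c1)C=C(CCCCCCCCCCCOCc3ccccc3)OC2=O | intermediate
10 | (R)-3-[11-(benzyloxy)undecyl]-6,8-dimethoxy-3,4-dihydroisocoumarin | COc1cc(OC)c2c(c1)C[C@@H](CCCCCCCCCCCOCc3ccccc3)OC2=O | intermediate
11 | (R)-8-hydroxy-3-(11-hydroxyundecyl)-6-methoxy-3,4-dihydroisocoumarin | COc1cc(O)c2c(c1)C[C@@H](CCCCCCCCCCCO)OC2=O | target

## Step count and least certain steps

Total step count: 5. Longest linear sequence: 5 steps (1 to 2 to 6 to 9 to 10 to 11); 3 and 7 enter as purchased materials.

Step 3 (key step). The most likely failures are protodecarboxylation of the electron-rich acid under silver salt and heat, slow carbene transfer with competing decomposition of the enolisable alkyl keto ylide, and arrest at the open keto acid stage. The fallback changes the directing group and the ring-closing event. It sets out from 7, which is converted with CDI, O-methylhydroxylamine hydrochloride and Et3N into N-methoxy-2,4-dimethoxybenzamide F1. This amide binds rhodium more strongly and cannot decarboxylate. The annulation of F1 with 6 under [Cp*RhCl2]2 catalysis is a known reaction type for trivalent rhodium; with an acidic additive it should close through the amide oxygen with loss of O-methylhydroxylamine, and it returns to the route at 9.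

Step 4. The most likely failure is insufficient facial discrimination, because the long flexible chain at C3 and the peri-methoxy group near the carbonyl may disturb the substrate binding on which the catalyst relies; incomplete conversion is the second concern. The fallback gives up catalyst-controlled hydrogenation and carries the stereocentre in a resolved epoxide. It sets out from 6 and uses 7. Anhydrous HCl in THF should convert 6 into 13-(benzyloxy)-1-chlorotridecan-2-one F2 with loss of dimethyl sulfoxide. NaBH4 in methanol then gives racemic 13-(benzyloxy)-1-chlorotridecan-2-ol F3, and aqueous NaOH closes it to racemic 2-[11-(benzyloxy)undecyl]oxirane F4. Hydrolytic kinetic resolution of F4 with (salen)Co(OAc) and 0.55 equiv of water leaves (R)-2-[11-(benzyloxy)undecyl]oxirane F5; the catalyst enantiomer is chosen so that the (S)-oxirane is hydrolysed, and for a simple alkyl oxirane this is expected to be the (R,R)-complex. Carboxylate-directed ortho-C–H alkylation of 7 with F5 (Pd(OAc)2, a mono-N-protected amino acid ligand, KOAc, (CF3)2CHOH) should attack the CH2 terminus of the oxirane, leave the stereocentre untouched and lactonise in the same pot. This path bypasses 9 and returns to the route at 10.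

Step 5. The most likely failures are benzyl transfer to C5 or C7 of ring A if trapping is too slow, incomplete cleavage of the primary benzyl ether at low temperature, and loss of the C6 methyl ether on prolonged exposure. The fallback separates the two deprotections and uses orthogonal chemistry. It sets out from 10. Hydrogenolysis (H2, Pd/C, ethyl acetate) should give (R)-3-(11-hydroxyundecyl)-6,8-dimethoxy-3,4-dihydroisocoumarin F6, the same structure as A5. Chelation-controlled demethylation of F6 with MgI2 etherate in toluene then removes only the methyl group peri to the carbonyl and returns to the route at 11.

Step 2. The most likely failures are enolisation of the acyl imidazolide by the basic ylide (loss of acyl donor through ketene-type pathways) and double acylation of the ylide. The fallback changes the acyl donor to an isolated ester. It sets out from 2, which is esterified (MeOH, cat. H2SO4, reflux) to methyl 12-(benzyloxy)dodecanoate F7. Addition of F7 to 4 in refluxing THF, the classical ester acylation of the methylide, returns to the route at 6.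

## Further compounds

F1 | step 3 | N-methoxy-2,4-dimethoxybenzamide | COc1ccc(C(=O)NOC)c(OC)c1
F2 | step 4 | 13-(benzyloxy)-1-chlorotridecan-2-one | ClCC(=O)CCCCCCCCCCCOCc1ccccc1
F3 | step 4 | racemic 13-(benzyloxy)-1-chlorotridecan-2-ol | ClCC(O)CCCCCCCCCCCOCc1ccccc1
F4 | step 4 | racemic 2-[11-(benzyloxy)undecyl]oxirane | C1OC1CCCCCCCCCCCOCc2ccccc2
F5 | step 4 | (R)-2-[11-(benzyloxy)undecyl]oxirane | C1O[C@@H]1CCCCCCCCCCCOCc2ccccc2
F6 | step 5 | (R)-3-(11-hydroxyundecyl)-6,8-dimethoxy-3,4-dihydroisocoumarin | COc1cc(OC)c2c(c1)C[C@@H](CCCCCCCCCCCO)OC2=O
F7 | step 2 | methyl 12-(benzyloxy)dodecanoate | COC(=O)CCCCCCCCCCCOCc1ccccc1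
A1 | alternative 1 | 1,3-dimethoxy-1-(trimethylsilyloxy)buta-1,3-diene | COC(=C)C=C(OC)O[Si](C)(C)C
A2 | alternative 1 | methyl (R)-16-(tert-butyldimethylsilyloxy)-5-(triethylsilyloxy)hexadec-2-ynoate | COC(=O)C#CC[C@@H](CCCCCCCCCCCO[Si](C)(C)C(C)(C)C)O[Si](CC)(CC)CC
A3 | alternative 1 | methyl (R)-2-[13-(tert-butyldimethylsilyloxy)-2-(triethylsilyloxy)tridecyl]-6-hydroxy-4-methoxybenzoate | COC(=O)c1c(O)cc(OC)cc1C[C@@H](CCCCCCCCCCCO[Si](C)(C)C(C)(C)C)O[Si](CC)(CC)CC
A4 | alternative 2 | racemic 2-(11-hydroxyundecyl)-5,7-dimethoxyindan-1-one | COc1cc(OC)c2c(c1)CC(CCCCCCCCCCCO)C2=O
A5 | alternative 2 | (R)-3-(11-hydroxyundecyl)-6,8-dimethoxy-3,4-dihydroisocoumarin | COc1cc(OC)c2c(c1)C[C@@H](CCCCCCCCCCCO)OC2=O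
A6 | alternative 3 | (R)-6-[17-(benzyloxy)-2,4-dioxo-6-(triethylsilyloxy)heptadecyl]-2,2-dimethyl-4H-1,3-dioxin-4-one | CC1(C)OC(=O)C=C(CC(=O)CC(=O)C[C@@H](CCCCCCCCCCCOCc2ccccc2)O[Si](CC)(CC)CC)O1
A7 | alternative 3 | (R)-5-[13-(benzyloxy)-2-(triethylsilyloxy)tridecyl]-7-hydroxy-2,2-dimethyl-4H-benzo[d][1,3]dioxin-4-one | CC1(C)OC(=O)c2c(C[C@@H](CCCCCCCCCCCOCc3ccccc3)O[Si](CC)(CC)CC)cc(O)cc2O1
A8 | alternative 3 | (R)-3-[11-(benzyloxy)undecyl]-6,8-dihydroxy-3,4-dihydroisocoumarin | Oc1cc(O)c2c(c1)C[C@@H](CCCCCCCCCCCOCc3ccccc3)OC2=O
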